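Ring C, the resorcinol ring of the biaryl, is built rather than coupled. C1 bears phenol ring B, C3 the acyl arm to ring D, and C4 and C6 the hydroxyls. Its C4–C5–C6–C1 segment therefore has the 1,3-dioxygenation of an acetoacetate dienolate, and C2–C3 map onto a terminal ynone. One Diels–Alder benzannulation forms C1–C2 and C3–C4 and, after loss of methanol and silicon, leaves aryl, acyl and both oxygens in place. The precursor is a 4-aryl-1,3-dimethoxy-1-silyloxybutadiene carrying brominated ring B, met by the ynone carrying ring D. The bromine later accepts the arm to ring A, the terminal 2,4-dihydroxyphenyl ketone.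

Key step: step 6

Labels: in ring B, C1 carries the CH2CH2CO arm to ring A, C3 carries ring C and C4 carries the hydroxyl; ring D is the terminal 4-hydroxyphenyl ring.
Remark: the target has no stereocentre, and its biaryl axis, flanked by only two ortho hydroxyl groups, is taken to rotate freely, so no stereochemical element needs control.

Step 1
Reactants: 1 (5-bromo-2-methoxyphenyl)acetic acid
Product: 3 methyl 4-(5-bromo-2-methoxyphenyl)-3-oxobutanoate, via acyl imidazolide 2 (not isolated)
Conditions: 1,1'-carbonyldiimidazole, THF, rt; then KO2CCH2CO2Me, MgCl2, Et3N, MeCN, rt → 40 °C; 1 M HCl work-up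
Reagents that add atoms: potassium methyl malonate, COC(=O)CC(=O)[O-].[K+]
Why: The decarboxylative Claisen homologation of an activated acid with a magnesium malonate half-ester (Masamune–Brooks reaction) gives the β-keto ester under almost neutral conditions that leave the aryl bromide and the methyl ether untouched.

Step 2
Reactants: 3 methyl 4-(5-bromo-2-methoxyphenyl)-3-oxobutanoate
Product: 4 methyl (E)-4-(5-bromo-2-methoxyphenyl)-3-methoxybut-2-enoate
Conditions: HC(OMe)3, H2SO4 (cat.), MeOH, 50 °C
Reagents that add atoms: trimethyl orthoformate, COC(OC)OC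
Why: Acid-catalysed ketalisation by the orthoester followed by loss of methanol (enol etherification of a β-keto ester) should give the conjugated E enol ether with methoxy and ester trans; a minor double-bond isomer would feed the same dienolate in step 3.

Step 3
Reactants: 4 methyl (E)-4-(5-bromo-2-methoxyphenyl)-3-methoxybut-2-enoate
Product: 6 (1Z,3Z)-4-(5-bromo-2-methoxyphenyl)-1,3-dimethoxy-1-(trimethylsilyloxy)buta-1,3-diene, via lithium dienolate 5 (not isolated)
Conditions: LiN(iPr)2 (1.1 equiv), THF, −78 °C; Me3SiCl (1.3 equiv), −78 °C → rt; pentane, filtration under Ar, used crude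
Reagents that add atoms: chlorotrimethylsilane, C[Si](C)(C)Cl
Why: γ-Deprotonation of a 3-alkoxy enoate and O-silylation of the extended enolate is the standard entry to Brassard-type dienes; the benzylic γ-protons are the most acidic in 4, allylic 1,3-strain turns the aryl group away from the ester during deprotonation so that it ends outward (3Z), and the aryl bromide is inert to the amide base at −78 °C.

Step 4
Reactants: 7 3-(4-methoxyphenyl)propanoic acid
Product: 9 N-methoxy-3-(4-methoxyphenyl)-N-methylpropanamide, via acyl imidazolide 8 (not isolated)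
Conditions: 1,1'-carbonyldiimidazole, CH2Cl2, rt; then MeNH(OMe)·HCl, rt
Reagents that add atoms: N,O-dimethylhydroxylamine hydrochloride, CNOC.Cl
Why: Weinreb amide formation through the acyl imidazolide needs no further base, because the released imidazole takes up the hydrogen chloride, and nothing else in 7 can react.

Step 5
Reactants: 9 N-methoxy-3-(4-methoxyphenyl)-N-methylpropanamide; 10 ethynylmagnesium bromide
Product: 12 5-(4-methoxyphenyl)pent-1-yn-3-one, via tetrahedral magnesium chelate 11 (not isolated)
Conditions: HC≡CMgBr (0.5 M in THF, 2.5 equiv), THF, 0 °C → rt; transferred into ice-cold 1 M HCl/Et2O; kept cold and used promptly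
Reagents that add atoms: none
Why: In this Weinreb ketone synthesis chelate 11 persists until the quench so that only one alkynyl group adds, and the inverse acidic quench protonates the released N,O-dimethylhydroxylamine before it can add to the ynone in conjugate fashion.

Step 6
Reactants: 6 (1Z,3Z)-4-(5-bromo-2-methoxyphenyl)-1,3-dimethoxy-1-(trimethylsilyloxy)buta-1,3-diene; 12 5-(4-methoxyphenyl)pent-1-yn-3-one
Product: 15 1-[5-(5-bromo-2-methoxyphenyl)-2-hydroxy-4-methoxyphenyl]-3-(4-methoxyphenyl)propan-1-one, via cyclohexa-1,4-diene adduct 13 (not isolated), via aryl trimethylsilyl ether 14 (not isolated)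
Conditions: 6 (1.5 equiv), toluene, Ar, rt → 90 °C; then 1 M HCl, THF, rt
Reagents that add atoms: none
Why: Three oxygen donors make the aryl-bearing terminus of 6 its most nucleophilic carbon, so it bonds to the unsubstituted β-carbon of ynone 12 (C1–C2 of ring C) while the ketene acetal carbon bonds to the acyl-bearing α-carbon (C3–C4), in a thermal (4+2) cycloaddition in which the first bond runs well ahead of the second. Ring C is thus closed by intermolecular cycloaddition as the six-membered cyclohexa-1,4-diene 13, whose doubly allylic C1–H and C4 methoxy group leave as methanol in a 1,4-elimination to give aryl silyl ether 14, and dilute acid then frees the C4 phenol, which is held by a hydrogen bond to the new ketone. The closest known reaction type is the Diels–Alder benzannulation of Brassard-type 1,1,3-trioxygenated butadienes with acetylenic ketones and esters to resorcinol derivatives, and the aryl group on the diene terminus only extends the substitution pattern. No stereocentre has to be controlled, because both sp3 carbons of 13 become aromatic in the same flask. The one selectivity required is regiochemical, and it is secured by the matched polarisation of the two partners and by the fact that the alkyne carbon meeting the crowded diene end carries only hydrogen. The outward (3Z) aryl group keeps the s-cis conformer accessible, and the aryl bromide, the methyl ethers and the enolisable ketone are indifferent to neutral heating.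

Step 7
Reactants: 16 methyl 2,4-dimethoxybenzoate
Product: 17 1-(2,4-dimethoxyphenyl)cyclopropan-1-ol
Conditions: EtMgBr (3 equiv, slow addition), Ti(OiPr)4 (20 mol %), THF, 0 °C → rt; H2O quench, filtration through Celite
Reagents that add atoms: ethylmagnesium bromide, CC[Mg]Br
Why: In the Kulinkovich cyclopropanation the titanacyclopropane formed from EtMgBr and Ti(OiPr)4 acts as a 1,2-dicarbanion that adds twice to the ester carbonyl, the aryl methyl ethers being inert and the neutral quench sparing the acid-sensitive cyclopropanol.

Step 8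
Reactants: 15 1-[5-(5-bromo-2-methoxyphenyl)-2-hydroxy-4-methoxyphenyl]-3-(4-methoxyphenyl)propan-1-one; 17 1-(2,4-dimethoxyphenyl)cyclopropan-1-ol
Product: 18 1-(2,4-dimethoxyphenyl)-3-[3-{4-hydroxy-2-methoxy-5-[3-(4-methoxyphenyl)propanoyl]phenyl}-4-methoxyphenyl]propan-1-one
Conditions: Pd(OAc)2 (5 mol %), XPhos (2-dicyclohexylphosphino-2',4',6'-triisopropylbiphenyl, 10 mol %), Cs2CO3 (3 equiv), 17 (1.5 equiv), toluene, 80 °C
Reagents that add atoms: none
Why: This is the palladium-catalysed ring-opening cross-coupling of a tertiary cyclopropanol with an aryl bromide (homoenolate arylation), running through oxidative addition of C–Br to zerovalent palladium, alkoxide exchange, β-carbon elimination and a reductive elimination that the bulky phosphine favours over β-hydride elimination; the chelated, weakly nucleophilic phenol travels as its caesium salt, for which the extra base is supplied.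

Step 9
Reactants: 18 1-(2,4-dimethoxyphenyl)-3-[3-{4-hydroxy-2-methoxy-5-[3-(4-methoxyphenyl)propanoyl]phenyl}-4-methoxyphenyl]propan-1-one
Product: 19 1-(2,4-dihydroxyphenyl)-3-[3-{2,4-dihydroxy-5-[3-(4-hydroxyphenyl)propanoyl]phenyl}-4-hydroxyphenyl]propan-1-one (CID44566750)
Conditions: BBr3 (12 equiv), CH2Cl2, −78 °C → rt; then ice-water
Reagents that add atoms: none
Why: Lewis-acid cleavage of aryl methyl ethers with BBr3 (complexation at oxygen, bromide attack on methyl, hydrolysis of the aryl borates) should remove all five methyl groups, while the saturated aryl ketones and the biaryl are stable to the reagent.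

Compound list
1 | (5-bromo-2-methoxyphenyl)acetic acid | COc1ccc(Br)cc1CC(=O)O | starting material
2 | 2-(5-bromo-2-methoxyphenyl)-1-(1H-imidazol-1-yl)ethan-1-one (acyl imidazolide, not isolated) | COc1ccc(Br)cc1CC(=O)n1ccnc1 | intermediate
3 | methyl 4-(5-bromo-2-methoxyphenyl)-3-oxobutanoate | COC(=O)CC(=O)Cc1cc(Br)ccc1OC | intermediate
4 | methyl (E)-4-(5-bromo-2-methoxyphenyl)-3-methoxybut-2-enoate | COC(=O)/C=C(/OC)Cc1cc(Br)ccc1OC | intermediate
5 | lithium dienolate of 4 (not isolated) | [Li+].CO/C([O-])=C/C(OC)=C/c1cc(Br)ccc1OC | intermediate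
6 | (1Z,3Z)-4-(5-bromo-2-methoxyphenyl)-1,3-dimethoxy-1-(trimethylsilyloxy)buta-1,3-diene (aryl outward at C3=C4; the C1=C2 geometry is of no consequence) | CO/C(O[Si](C)(C)C)=C/C(OC)=C/c1cc(Br)ccc1OC | intermediate
7 | 3-(4-methoxyphenyl)propanoic acid | COc1ccc(CCC(=O)O)cc1 | starting material
8 | 1-(1H-imidazol-1-yl)-3-(4-methoxyphenyl)propan-1-one (acyl imidazolide, not isolated) | COc1ccc(CCC(=O)n2ccnc2)cc1 | intermediate
9 | N-methoxy-3-(4-methoxyphenyl)-N-methylpropanamide | COc1ccc(CCC(=O)N(C)OC)cc1 | intermediate
10 | ethynylmagnesium bromide | C#C[Mg]Br | starting material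
11 | bromomagnesium alkoxide of 3-[methoxy(methyl)amino]-5-(4-methoxyphenyl)pent-1-yn-3-ol (tetrahedral chelate, racemic, not isolated) | C#CC(CCc1ccc(OC)cc1)(O[Mg]Br)N(C)OC | intermediate
12 | 5-(4-methoxyphenyl)pent-1-yn-3-one | C#CC(=O)CCc1ccc(OC)cc1 | intermediate
13 | 1-[3-(5-bromo-2-methoxyphenyl)-4,6-dimethoxy-6-(trimethylsilyloxy)cyclohexa-1,4-dien-1-yl]-3-(4-methoxyphenyl)propan-1-one (diastereomer mixture, both centres lost in the same flask, not isolated) | COC1=CC(OC)(O[Si](C)(C)C)C(C(=O)CCc2ccc(OC)cc2)=CC1c1cc(Br)ccc1OC | intermediate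
14 | 1-[5-(5-bromo-2-methoxyphenyl)-4-methoxy-2-(trimethylsilyloxy)phenyl]-3-(4-methoxyphenyl)propan-1-one (not isolated) | COc1ccc(CCC(=O)c2cc(-c3cc(Br)ccc3OC)c(OC)cc2O[Si](C)(C)C)cc1 | intermediate
15 | 1-[5-(5-bromo-2-methoxyphenyl)-2-hydroxy-4-methoxyphenyl]-3-(4-methoxyphenyl)propan-1-one | O=C(CCc1ccc(OC)cc1)c1cc(-c2cc(Br)ccc2OC)c(OC)cc1O | intermediate
16 | methyl 2,4-dimethoxybenzoate | COC(=O)c1ccc(OC)cc1OC | starting material
17 | 1-(2,4-dimethoxyphenyl)cyclopropan-1-ol | OC1(CC1)c1ccc(OC)cc1OC | intermediate
18 | 1-(2,4-dimethoxyphenyl)-3-[3-{4-hydroxy-2-methoxy-5-[3-(4-methoxyphenyl)propanoyl]phenyl}-4-methoxyphenyl]propan-1-one | COc1ccc(CCC(=O)c2cc(-c3cc(CCC(=O)c4ccc(OC)cc4OC)ccc3OC)c(OC)cc2O)cc1 | intermediate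
19 | 1-(2,4-dihydroxyphenyl)-3-[3-{2,4-dihydroxy-5-[3-(4-hydroxyphenyl)propanoyl]phenyl}-4-hydroxyphenyl]propan-1-one | O=C(CCc1ccc(O)c(-c2cc(C(=O)CCc3ccc(O)cc3)c(O)cc2O)c1)c1ccc(O)cc1O | target

Total step count: 9. Longest linear sequence: 6 steps (1, 2, 3, 6, 8, 9).

Steps most likely to fail

1. Step 6.
- **Risk:** The ortho-substituted aryl group may slow bond formation at the diene terminus. Oligomerisation of the ynone, protodesilylation of the diene or attack through the α-carbon of the dienolate could then take over. Loss of the silyloxy group in place of the methoxy group on aromatisation would be harmless, since the extra methyl ether would fall in step 9.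
- **Fallback (sets out from 7, comes back at 15):** Ring C is bought instead of built, and the biaryl bond is made by cross-coupling. Acid 7 acylates 3-methoxyphenol in BF3·OEt2 at 85 °C (Friedel–Crafts/Fries acylation ortho to the hydroxyl) to give 1-(2-hydroxy-4-methoxyphenyl)-3-(4-methoxyphenyl)propan-1-one F1. N-Iodosuccinimide with catalytic CF3CO2H in MeCN iodinates the position para to the hydroxyl and ortho to the methoxy group, giving 1-(2-hydroxy-5-iodo-4-methoxyphenyl)-3-(4-methoxyphenyl)propan-1-one F2. A Suzuki–Miyaura coupling with commercial (5-bromo-2-methoxyphenyl)boronic acid (Pd(PPh3)4, Na2CO3, dioxane–water, 60 °C) then gives 15, because the C–I bond adds to zerovalent palladium well before C–Br.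

2. Step 8.
- **Risk:** β-Hydride elimination from the palladium homoenolate, base-induced isomerisation of the cyclopropanol to the ethyl ketone, or binding of the phenoxide to palladium may erode the coupling.
- **Fallback (sets out from 15, comes back at 18):** The arm is attached by Heck arylation of an allylic alcohol, which needs no cyclopropanol. Vinylmagnesium bromide is added to commercial 2,4-dimethoxybenzaldehyde (THF, 0 °C) to give racemic 1-(2,4-dimethoxyphenyl)prop-2-en-1-ol F3. Bromide 15 is then coupled with it (Pd(OAc)2, P(o-tol)3, NaHCO3, DMF, 100 °C). Insertion at the terminal alkene carbon, β-hydride elimination toward the carbinol and tautomerisation of the enol deliver the saturated ketone 18 directly.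

3. Step 3.
- **Risk:** Silylation at carbon instead of oxygen, an inward aryl geometry at C3=C4, or hydrolysis during handling may leave too little reactive diene.
- **Fallback (sets out from 3, comes back at 15):** A bis(silyloxy) diene is used, a family in which 4-aryl members are established. β-Keto ester 3 is silylated under soft conditions (Me3SiCl, Et3N, toluene, rt) to methyl (Z)-4-(5-bromo-2-methoxyphenyl)-3-(trimethylsilyloxy)but-2-enoate F4. LiN(iPr)2 and Me3SiCl at −78 °C convert it into (1Z,3Z)-4-(5-bromo-2-methoxyphenyl)-1-methoxy-1,3-bis(trimethylsilyloxy)buta-1,3-diene F5. Cycloaddition with 12 and acidic work-up should give 1-[5-(5-bromo-2-methoxyphenyl)-2,4-dihydroxyphenyl]-3-(4-methoxyphenyl)propan-1-one F6. MeI (1 equiv) with K2CO3 in acetone then methylates only the hydroxyl that is not hydrogen-bonded to the ketone, which gives 15.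

Further compounds
F1 | step 6 | 1-(2-hydroxy-4-methoxyphenyl)-3-(4-methoxyphenyl)propan-1-one | COc1ccc(CCC(=O)c2ccc(OC)cc2O)cc1
F2 | step 6 | 1-(2-hydroxy-5-iodo-4-methoxyphenyl)-3-(4-methoxyphenyl)propan-1-one | COc1ccc(CCC(=O)c2cc(I)c(OC)cc2O)cc1
F3 | step 8 | 1-(2,4-dimethoxyphenyl)prop-2-en-1-ol (racemic) | C=CC(O)c1ccc(OC)cc1OC
F4 | step 3 | methyl (Z)-4-(5-bromo-2-methoxyphenyl)-3-(trimethylsilyloxy)but-2-enoate | COC(=O)/C=C(\O[Si](C)(C)C)Cc1cc(Br)ccc1OC
F5 | step 3 | (1Z,3Z)-4-(5-bromo-2-methoxyphenyl)-1-methoxy-1,3-bis(trimethylsilyloxy)buta-1,3-diene | CO/C(O[Si](C)(C)C)=C/C(O[Si](C)(C)C)=C/c1cc(Br)ccc1OC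
F6 | step 3 | 1-[5-(5-bromo-2-methoxyphenyl)-2,4-dihydroxyphenyl]-3-(4-methoxyphenyl)propan-1-one | COc1ccc(CCC(=O)c2cc(-c3cc(Br)ccc3OC)c(O)cc2O)cc1
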